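**Plan**

1. Retrosynthesis (side chain numbered C1' onward from C2): the first cut is C8'–C9', between the methyl-bearing olefinic carbon C8' and the chain CH2 C9'. It gives a C31 homoallylic pinacol boronate and a chroman-bound (Z)-2-iodoalkene. The boronate is then cut at CH2–B and at the mid-chain CH–CH2 bond (two farnesyl units). The chroman half is cut at C7'=C8', C5'–C6', O1–C8a and C4–C4a, back to (R)-linalool and 1,4-dimethoxy-2,3-dimethylbenzene.
2. Forward: two farnesyl pieces are joined by sulfone alkylation and homologated by one carbon to the boronate. Separately, the ring O1–C2–C3–C4–C4a–C8a is closed on a linalool-derived quinone and the chain is grown from its terminal (E)-methyl group. The halves are united last, before desilylation.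
3. Stereochemistry: C2 (R) is the carbinol carbon of (R)-linalool, whose C–O bond is never broken. Four E olefins come unchanged from (2E,6E)-farnesyl units, C3'=C4' and C19'=C20' from E-selective SeO2 oxidation, and C7'=C8' is fixed in the union.
4. Enabling feature: C8' is a methyl-bearing olefinic carbon whose neighbour C9' is an unactivated CH2 of a primary alkyl chain. Such an alkyl group migrates from boron to the alpha carbon of an alkenylboronate with inversion of olefin geometry. A Z iodide from a kinetic Wittig step is therefore translated into the E olefin C7'=C8' in the same event that forms C8'–C9'.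

Key step: step 17

Remark: commercial (R)-(−)-linalool is taken as enantiomerically enriched natural material; the target can be no purer in enantiomer than this starting material.
Remark: acetaldehyde N-tert-butylimine is treated as a purchased reagent (otherwise it is made by condensing acetaldehyde with tert-butylamine).

**Route**

Step 1
Reactants: 1 (2E,6E)-farnesyl acetate
Product: 2 (2E,6E,10E)-12-hydroxy-3,7,11-trimethyldodeca-2,6,10-trien-1-yl acetate
Conditions: SeO2 (cat.), t-BuOOH, salicylic acid (cat.), CH2Cl2, 0 °C to rt, stopped at partial conversion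
Reagents that add atoms: tert-butyl hydroperoxide, CC(C)(C)OO; SeO2, O=[Se]=O
Why: SeO2-catalysed allylic oxidation (ene reaction, then [2,3]-sigmatropic shift) attacks the (E)-methyl group of the terminal, most electron-rich trisubstituted olefin, far from the deactivating acetate, and should give the E primary allylic alcohol.

Step 2
Reactants: 2 (2E,6E,10E)-12-hydroxy-3,7,11-trimethyldodeca-2,6,10-trien-1-yl acetate
Product: 3 (2E,6E,10E)-12-bromo-3,7,11-trimethyldodeca-2,6,10-trien-1-yl acetate
Conditions: CBr4, PPh3, CH2Cl2, 0 °C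
Reagents that add atoms: carbon tetrabromide, BrC(Br)(Br)Br
Why: The Appel reaction converts the primary allylic alcohol into the bromide under neutral conditions that should neither shift nor isomerise the olefins nor touch the acetate.

Step 3
Reactants: 4 (2E,6E)-farnesyl bromide
Product: 5 (2E,6E)-farnesyl phenyl sulfone
Conditions: PhSO2Na, DMF, rt
Reagents that add atoms: sodium benzenesulfinate, [Na+].[O-]S(=O)c1ccccc1
Why: SN2 displacement of the primary allylic bromide by the sulfur of benzenesulfinate should give the allylic sulfone without allylic transposition.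

Step 4
Reactants: 5 (2E,6E)-farnesyl phenyl sulfone; 3 (2E,6E,10E)-12-bromo-3,7,11-trimethyldodeca-2,6,10-trien-1-yl acetate
Product: 7 (2E,6E,10E,14E,18E)-3,7,11,15,19,23-hexamethyl-13-(phenylsulfonyl)tetracosa-2,6,10,14,18,22-hexaen-1-yl acetate, via alpha-lithio farnesyl phenyl sulfone 6 (not isolated)
Conditions: n-BuLi, THF/DMPU, −78 °C; then 3, −78 to −40 °C
Reagents that add atoms: none
Why: Alkylation of the sulfone-stabilised allylic carbanion at its alpha carbon by the primary allylic bromide (Julia-type sulfone coupling) joins the two C15 units head to tail faster than the carbanion attacks the acetate at −78 °C; the sulfone-bearing centre is racemic and is removed in step 5.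

Step 5
Reactants: 7 (2E,6E,10E,14E,18E)-3,7,11,15,19,23-hexamethyl-13-(phenylsulfonyl)tetracosa-2,6,10,14,18,22-hexaen-1-yl acetate
Product: 8 (all-E)-hexaprenol
Conditions: LiBHEt3 (excess), THF, −78 to 0 °C; then Pd(dppp)Cl2 (5 mol %), 0 °C to rt
Reagents that add atoms: none
Why: Hydride first cleaves the acetate, then zerovalent palladium formed from Pd(dppp)Cl2 ionises the allylic sulfone and hydride is delivered to the less substituted terminus of the allyl complex (palladium-catalysed reductive desulfonylation), which should leave the C14=C15 olefin in place and E.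

Step 6
Reactants: 8 (all-E)-hexaprenol
Product: 9 (all-E)-hexaprenyl bromide
Conditions: CBr4, PPh3, CH2Cl2, 0 °C
Reagents that add atoms: carbon tetrabromide, BrC(Br)(Br)Br
Why: The Appel reaction gives the primary allylic bromide under neutral conditions that should preserve all six olefins.

Step 7
Reactants: 9 (all-E)-hexaprenyl bromide
Product: 10 2-[(3E,7E,11E,15E,19E)-4,8,12,16,20,24-hexamethylpentacosa-3,7,11,15,19,23-hexaen-1-yl]-4,4,5,5-tetramethyl-1,3,2-dioxaborolane
Conditions: CH2(Bpin)2, NaOtBu, THF, 0 °C to rt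
Reagents that add atoms: bis[(pinacolato)boryl]methane, CC1(C)OB(CB2OC(C)(C)C(C)(C)O2)OC1(C)C
Why: tert-Butoxide adds to one boron of the geminal bis(boronate) and releases a boron-stabilised carbanion that should displace the primary allylic bromide at CH2 (deborylative alkylation), adding the carbon that becomes C9' together with the boron handle for step 17.

Step 8
Reactants: 11 1,4-dimethoxy-2,3-dimethylbenzene
Product: 12 1-bromo-2,5-dimethoxy-3,4-dimethylbenzene
Conditions: NBS (1.0 equiv), MeCN, 0 °C to rt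
Reagents that add atoms: N-bromosuccinimide, O=C1CCC(=O)N1Br
Why: Electrophilic aromatic bromination of the electron-rich arene occurs at one of its two equivalent free positions, ortho to a methoxy group, and one equivalent of NBS limits dibromination.

Step 9
Reactants: 13 (R)-(−)-linalool; 12 1-bromo-2,5-dimethoxy-3,4-dimethylbenzene
Product: 15 (3R)-1-(2,5-dimethoxy-3,4-dimethylphenyl)-3,7-dimethyloct-6-en-3-ol, via B-alkyl-9-BBN borane 14 (not isolated)
Conditions: 9-BBN (1.5 equiv), THF, 0 °C to rt; then 12, Pd(OAc)2 (cat.), SPhos (cat.), aq. K3PO4, 60 °C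
Reagents that add atoms: none
Why: 9-BBN hydroborates only the monosubstituted vinyl group, at its terminal carbon, and B-alkyl Suzuki–Miyaura coupling joins that carbon to the aryl bromide; the carbinol stereocentre is not involved and the trisubstituted olefin is inert.

Step 10
Reactants: 15 (3R)-1-(2,5-dimethoxy-3,4-dimethylphenyl)-3,7-dimethyloct-6-en-3-ol
Product: 16 2-[(3R)-3-hydroxy-3,7-dimethyloct-6-en-1-yl]-5,6-dimethyl-1,4-benzoquinone
Conditions: (NH4)2Ce(NO3)6, MeCN/H2O, 0 °C, short reaction time
Reagents that add atoms: water, O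
Why: Oxidative demethylation of the para-dimethoxyarene by tetravalent cerium (two one-electron oxidations, attack of water) gives the para-quinone, and the tertiary alcohol and trisubstituted olefin should survive the short, cold exposure.

Step 11
Reactants: 16 2-[(3R)-3-hydroxy-3,7-dimethyloct-6-en-1-yl]-5,6-dimethyl-1,4-benzoquinone
Product: 18 (2R)-2,7,8-trimethyl-2-(4-methylpent-3-en-1-yl)chroman-6-ol, via cyclic 8a-methoxy ketal 17 (not isolated)
Conditions: HC(OMe)3, MeOH, camphorsulfonic acid (cat.), rt; then Et3N, L-ascorbic acid, MeOH/THF, rt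
Reagents that add atoms: none
Why: The tertiary hydroxyl adds to the neighbouring quinone carbonyl to close the six-membered hemiketal, methanol exchange under water-scavenging conditions gives the cyclic mixed ketal, and two-electron reduction expels the methoxy group from C8a and aromatises the carbocycle, the reductive collapse known for 8a-alkoxy ketals of the tocopherol series; the C2–O bond is never broken, so C2 keeps the R configuration brought in by linalool.

Step 12
Reactants: 18 (2R)-2,7,8-trimethyl-2-(4-methylpent-3-en-1-yl)chroman-6-ol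
Product: 19 (2R)-2,7,8-trimethyl-2-(4-methylpent-3-en-1-yl)-6-(triisopropylsilyloxy)chroman
Conditions: TIPSCl, imidazole, DMF, 40 °C
Reagents that add atoms: chlorotriisopropylsilane, CC(C)[Si](Cl)(C(C)C)C(C)C
Why: Silylation of the hindered phenol masks the oxidation-prone chromanol against SeO2, strong bases, alkyllithiums and iodine in steps 13 to 17.

Step 13
Reactants: 19 (2R)-2,7,8-trimethyl-2-(4-methylpent-3-en-1-yl)-6-(triisopropylsilyloxy)chroman
Product: 20 (2E)-2-methyl-5-[(2R)-2,7,8-trimethyl-6-(triisopropylsilyloxy)chroman-2-yl]pent-2-en-1-ol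
Conditions: SeO2 (cat.), t-BuOOH, salicylic acid (cat.), CH2Cl2, rt, stopped at partial conversion
Reagents that add atoms: tert-butyl hydroperoxide, CC(C)(C)OO; SeO2, O=[Se]=O
Why: SeO2-catalysed allylic oxidation (ene reaction, [2,3]-sigmatropic shift) of the only olefin is selective for the (E)-methyl group and should give the E allylic alcohol, which fixes the C3'=C4' geometry.

Step 14
Reactants: 20 (2E)-2-methyl-5-[(2R)-2,7,8-trimethyl-6-(triisopropylsilyloxy)chroman-2-yl]pent-2-en-1-ol
Product: 21 (2R)-2-[(3E)-5-bromo-4-methylpent-3-en-1-yl]-2,7,8-trimethyl-6-(triisopropylsilyloxy)chroman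
Conditions: CBr4, PPh3, CH2Cl2, 0 °C; used at once
Reagents that add atoms: carbon tetrabromide, BrC(Br)(Br)Br
Why: The Appel reaction gives the primary allylic bromide under neutral conditions that should keep the E olefin and the aryl silyl ether intact.

Step 15
Reactants: 21 (2R)-2-[(3E)-5-bromo-4-methylpent-3-en-1-yl]-2,7,8-trimethyl-6-(triisopropylsilyloxy)chroman
Product: 23 (4E)-4-methyl-7-[(2R)-2,7,8-trimethyl-6-(triisopropylsilyloxy)chroman-2-yl]hept-4-enal, via N-tert-butyl imine 22 (not isolated)
Conditions: acetaldehyde N-tert-butylimine, LiN(iPr)2, THF, −78 to 0 °C; then 21, −78 to −20 °C; then aq. oxalic acid, rt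
Reagents that add atoms: acetaldehyde N-tert-butylimine, CC=NC(C)(C)C; water, O
Why: The lithium aza-enolate of the acetaldehyde imine is C-alkylated by the primary allylic bromide at CH2 (SN2, metalloenamine alkylation) and mild acid hydrolysis frees the aldehyde, adding C6' and C7' without touching the E olefin or the silyl ether.

Step 16
Reactants: 23 (4E)-4-methyl-7-[(2R)-2,7,8-trimethyl-6-(triisopropylsilyloxy)chroman-2-yl]hept-4-enal
Product: 24 (2R)-2-[(3E,7Z)-8-iodo-4-methylnona-3,7-dien-1-yl]-2,7,8-trimethyl-6-(triisopropylsilyloxy)chroman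
Conditions: EtPPh3I, n-BuLi, THF, rt; I2, −78 °C; NaN(SiMe3)2, −78 to −20 °C; then 23, −78 °C to rt
Reagents that add atoms: ethyltriphenylphosphonium iodide, CC[P+](c1ccccc1)(c1ccccc1)c1ccccc1.[I-]; iodine, II
Why: Stork–Zhao–Wittig olefination: the non-stabilised alpha-iodo ylide made in the flask reacts under kinetic control and should place iodine cis to the chain, giving the Z alkenyl iodide that step 17 inverts.

Step 17
Reactants: 24 (2R)-2-[(3E,7Z)-8-iodo-4-methylnona-3,7-dien-1-yl]-2,7,8-trimethyl-6-(triisopropylsilyloxy)chroman; 10 2-[(3E,7E,11E,15E,19E)-4,8,12,16,20,24-hexamethylpentacosa-3,7,11,15,19,23-hexaen-1-yl]-4,4,5,5-tetramethyl-1,3,2-dioxaborolane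
Product: 28 O-triisopropylsilyl plastochromanol-8, via alkenyllithium 25 (not isolated), via lithium alkenylboronate complex 26 (not isolated), via beta-iodoalkyl boronate 27 (not isolated)
Conditions: 24 (1.2 equiv), t-BuLi (2.4 equiv), Et2O/THF, −78 °C; then 10, −78 °C; then I2 (1.0 equiv), THF, −78 °C; then NaOMe, MeOH, −78 °C to rt
Reagents that add atoms: none
Why: Iodine–lithium exchange with retention gives alkenyllithium 25, which adds to the boron of 10 to form borate 26; iodine then activates the electron-rich borate olefin as an iodonium ion, the primary C31 alkyl group shifts from boron to C8' anti to the breaking C–I bond (1,2-metallate rearrangement) to give 27, and methoxide induces anti elimination of boron and iodide. The closest known reaction type is the Zweifel olefination of alkenyllithium-derived pinacol boronate complexes, including alpha-substituted ones that give trisubstituted olefins. No ring is closed and no stereocentre is formed; the only new stereoelement is the C7'=C8' geometry, which is controlled by the Z geometry of 24 through the anti migration and anti elimination, so that boron cis to C6' becomes C9' trans to C6' (E). The step needs chemoselectivity of iodine for one olefin out of eight and migration of carbon in preference to a pinacol oxygen: the borate-bearing olefin is by far the most nucleophilic, iodine is limited to one equivalent at −78 °C, the phenol is silylated so that no phenoxide is iodinated, and any excess 25 is simply returned to 24 by iodine. The C2 stereocentre and the six existing E olefins are not involved.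

Step 18
Reactants: 28 O-triisopropylsilyl plastochromanol-8
Product: 29 plastochromanol-8
Conditions: Bu4NF, THF, 0 °C, degassed; aq. NH4Cl work-up
Reagents that add atoms: none
Why: Fluoride cleaves the aryl silyl ether (strong Si–F bond) under conditions that should leave the eight olefins and the chroman untouched, giving the free chromanol.

**Compound list**

1 | (2E,6E)-farnesyl acetate | CC(C)=CCC/C(C)=C/CC/C(C)=C/COC(C)=O | starting material
2 | (2E,6E,10E)-12-hydroxy-3,7,11-trimethyldodeca-2,6,10-trien-1-yl acetate | OC/C(C)=C/CC/C(C)=C/CC/C(C)=C/COC(C)=O | intermediate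
3 | (2E,6E,10E)-12-bromo-3,7,11-trimethyldodeca-2,6,10-trien-1-yl acetate | BrC/C(C)=C/CC/C(C)=C/CC/C(C)=C/COC(C)=O | intermediate
4 | (2E,6E)-farnesyl bromide | CC(C)=CCC/C(C)=C/CC/C(C)=C/CBr | starting material
5 | (2E,6E)-farnesyl phenyl sulfone | CC(C)=CCC/C(C)=C/CC/C(C)=C/CS(=O)(=O)c1ccccc1 | intermediate
6 | alpha-lithio farnesyl phenyl sulfone | CC(C)=CCC/C(C)=C/CC/C(C)=C/C([Li])S(=O)(=O)c1ccccc1 | intermediate (not isolated)
7 | (2E,6E,10E,14E,18E)-3,7,11,15,19,23-hexamethyl-13-(phenylsulfonyl)tetracosa-2,6,10,14,18,22-hexaen-1-yl acetate, racemic at C13 | CC(C)=CCC/C(C)=C/CC/C(C)=C/C(C/C(C)=C/CC/C(C)=C/CC/C(C)=C/COC(C)=O)S(=O)(=O)c1ccccc1 | intermediate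
8 | (all-E)-hexaprenol, (2E,6E,10E,14E,18E)-3,7,11,15,19,23-hexamethyltetracosa-2,6,10,14,18,22-hexaen-1-ol | CC(C)=CCC/C(C)=C/CC/C(C)=C/CC/C(C)=C/CC/C(C)=C/CC/C(C)=C/CO | intermediate
9 | (all-E)-hexaprenyl bromide | CC(C)=CCC/C(C)=C/CC/C(C)=C/CC/C(C)=C/CC/C(C)=C/CC/C(C)=C/CBr | intermediate
10 | 2-[(3E,7E,11E,15E,19E)-4,8,12,16,20,24-hexamethylpentacosa-3,7,11,15,19,23-hexaen-1-yl]-4,4,5,5-tetramethyl-1,3,2-dioxaborolane | CC(C)=CCC/C(C)=C/CC/C(C)=C/CC/C(C)=C/CC/C(C)=C/CC/C(C)=C/CCB1OC(C)(C)C(C)(C)O1 | intermediate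
11 | 1,4-dimethoxy-2,3-dimethylbenzene | COc1ccc(OC)c(C)c1C | starting material
12 | 1-bromo-2,5-dimethoxy-3,4-dimethylbenzene | COc1cc(Br)c(OC)c(C)c1C | intermediate
13 | (R)-(−)-linalool, (3R)-3,7-dimethylocta-1,6-dien-3-ol | C=C[C@](C)(O)CCC=C(C)C | starting material
14 | (3S)-1-(9-borabicyclo[3.3.1]nonan-9-yl)-3,7-dimethyloct-6-en-3-ol (descriptor changed by priority only, geometry as in 13) | CC(C)=CCC[C@@](C)(O)CCB1C2CCCC1CCC2 | intermediate (not isolated)
15 | (3R)-1-(2,5-dimethoxy-3,4-dimethylphenyl)-3,7-dimethyloct-6-en-3-ol | COc1cc(CC[C@](C)(O)CCC=C(C)C)c(OC)c(C)c1C | intermediate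
16 | 2-[(3R)-3-hydroxy-3,7-dimethyloct-6-en-1-yl]-5,6-dimethyl-1,4-benzoquinone | CC1=C(C)C(=O)C(CC[C@](C)(O)CCC=C(C)C)=CC1=O | intermediate
17 | (2R)-8a-methoxy-2,7,8-trimethyl-2-(4-methylpent-3-en-1-yl)-2,3,4,8a-tetrahydro-6H-chromen-6-one, both C8a epimers | COC12O[C@](C)(CCC=C(C)C)CCC1=CC(=O)C(C)=C2C | intermediate (not isolated)
18 | (2R)-2,7,8-trimethyl-2-(4-methylpent-3-en-1-yl)chroman-6-ol | CC(C)=CCC[C@]1(C)CCc2cc(O)c(C)c(C)c2O1 | intermediate
19 | (2R)-2,7,8-trimethyl-2-(4-methylpent-3-en-1-yl)-6-(triisopropylsilyloxy)chroman | CC(C)=CCC[C@]1(C)CCc2cc(O[Si](C(C)C)(C(C)C)C(C)C)c(C)c(C)c2O1 | intermediate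
20 | (2E)-2-methyl-5-[(2R)-2,7,8-trimethyl-6-(triisopropylsilyloxy)chroman-2-yl]pent-2-en-1-ol | OC/C(C)=C/CC[C@]1(C)CCc2cc(O[Si](C(C)C)(C(C)C)C(C)C)c(C)c(C)c2O1 | intermediate
21 | (2R)-2-[(3E)-5-bromo-4-methylpent-3-en-1-yl]-2,7,8-trimethyl-6-(triisopropylsilyloxy)chroman | BrC/C(C)=C/CC[C@]1(C)CCc2cc(O[Si](C(C)C)(C(C)C)C(C)C)c(C)c(C)c2O1 | intermediate
22 | N-tert-butyl imine of aldehyde 23 | CC(C)(C)N=CCC/C(C)=C/CC[C@]1(C)CCc2cc(O[Si](C(C)C)(C(C)C)C(C)C)c(C)c(C)c2O1 | intermediate (not isolated)
23 | (4E)-4-methyl-7-[(2R)-2,7,8-trimethyl-6-(triisopropylsilyloxy)chroman-2-yl]hept-4-enal | O=CCC/C(C)=C/CC[C@]1(C)CCc2cc(O[Si](C(C)C)(C(C)C)C(C)C)c(C)c(C)c2O1 | intermediate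
24 | (2R)-2-[(3E,7Z)-8-iodo-4-methylnona-3,7-dien-1-yl]-2,7,8-trimethyl-6-(triisopropylsilyloxy)chroman | C/C(I)=C/CC/C(C)=C/CC[C@]1(C)CCc2cc(O[Si](C(C)C)(C(C)C)C(C)C)c(C)c(C)c2O1 | intermediate
25 | alkenyllithium from 24, lithium cis to the chain | C/C([Li])=C/CC/C(C)=C/CC[C@]1(C)CCc2cc(O[Si](C(C)C)(C(C)C)C(C)C)c(C)c(C)c2O1 | intermediate (not isolated)
26 | lithium alkenyl(C31-alkyl)pinacolboronate complex | [Li+].C/C(=C/CC/C(C)=C/CC[C@]1(C)CCc2cc(O[Si](C(C)C)(C(C)C)C(C)C)c(C)c(C)c2O1)[B-]1(CC/C=C(C)/CC/C=C(C)/CC/C=C(C)/CC/C=C(C)/CC/C=C(C)/CCC=C(C)C)OC(C)(C)C(C)(C)O1 | intermediate (not isolated)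
27 | beta-iodoalkyl pinacol boronate from anti addition across C7'=C8' (one of the two diastereomers shown; the other is inverted at both new centres) | C[C@@](CC/C=C(C)/CC/C=C(C)/CC/C=C(C)/CC/C=C(C)/CC/C=C(C)/CCC=C(C)C)(B1OC(C)(C)C(C)(C)O1)[C@H](I)CC/C(C)=C/CC[C@]1(C)CCc2cc(O[Si](C(C)C)(C(C)C)C(C)C)c(C)c(C)c2O1 | intermediate (not isolated)
28 | O-triisopropylsilyl plastochromanol-8 | CC(C)=CCC/C(C)=C/CC/C(C)=C/CC/C(C)=C/CC/C(C)=C/CC/C(C)=C/CC/C(C)=C/CC/C(C)=C/CC[C@]1(C)CCc2cc(O[Si](C(C)C)(C(C)C)C(C)C)c(C)c(C)c2O1 | intermediate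
29 | plastochromanol-8 | CC(C)=CCC/C(C)=C/CC/C(C)=C/CC/C(C)=C/CC/C(C)=C/CC/C(C)=C/CC/C(C)=C/CC/C(C)=C/CC[C@]1(C)CCc2cc(O)c(C)c(C)c2O1 | target

**Step count and risks**

Total: 18 steps. Longest linear sequence: 11 steps (steps 8 to 18, from 11 to 29). The boronate branch takes steps 1 to 7 and enters at step 17.

Step 11 (ketalisation and reductive collapse). What may go wrong: ketal formation at the other, less hindered carbonyl; conjugate addition of methanol; or reduction of unreacted quinone to the hydroquinone, whose acid-induced ring closure would erode the configuration at C2. Fallback: the ketal is reached by oxidative dearomatisation of a para-methoxyphenol instead of by ketalisation of the quinone. It sets out from borane 14 and comes back at ketal 17. Commercial 2,3-dimethylhydroquinone is monomethylated (MeOH, H2SO4, NaNO2 cat.) to 4-methoxy-2,3-dimethylphenol F1, acetylated (Ac2O, pyridine) to 4-methoxy-2,3-dimethylphenyl acetate F2 and brominated ortho to the methoxy group (NBS, MeCN) to 5-bromo-4-methoxy-2,3-dimethylphenyl acetate F3. Suzuki–Miyaura coupling of F3 with 14 (Pd(OAc)2, SPhos, aq. NaOH, which also cleaves the acetate) should give 5-[(3R)-3-hydroxy-3,7-dimethyloct-6-en-1-yl]-4-methoxy-2,3-dimethylphenol F4. Oxidation with PhI(OAc)2 in MeCN at 0 °C then lets the tethered tertiary hydroxyl trap the cation at C8a, which gives 17 for the ascorbic acid reduction of step 11.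

Step 17 (boronate union). What may go wrong: incomplete borate formation from the hindered alpha-methyl alkenyllithium; protonation of 25; attack of iodine on isolated olefins once the borate is consumed; or partial syn elimination that would erode the E geometry. Fallback: a retentive cross-coupling replaces the invertive boron shift. It sets out from aldehyde 23 and boronate 10 and comes back at 28. Aldehyde 23 is homologated with dimethyl (1-diazo-2-oxopropyl)phosphonate (K2CO3, MeOH; Ohira–Bestmann reagent) to (2R)-2-[(3E)-4-methyloct-3-en-7-yn-1-yl]-2,7,8-trimethyl-6-(triisopropylsilyloxy)chroman F5 and methylated (n-BuLi, MeI) to the corresponding 2-alkyne, (2R)-2-[(3E)-4-methylnon-3-en-7-yn-1-yl]-2,7,8-trimethyl-6-(triisopropylsilyloxy)chroman F6. Hydrozirconation (Cp2Zr(H)Cl in excess, THF, 50 °C, equilibration of zirconium to the methyl-bearing carbon; then I2) should give the E iodide, (2R)-2-[(3E,7E)-8-iodo-4-methylnona-3,7-dien-1-yl]-2,7,8-trimethyl-6-(triisopropylsilyloxy)chroman F7. Boronate 10 is oxidised (NaBO3·4H2O, THF/H2O) to (3E,7E,11E,15E,19E)-4,8,12,16,20,24-hexamethylpentacosa-3,7,11,15,19,23-hexaen-1-ol F8 and converted (I2, PPh3, imidazole) into the corresponding 1-iodide, (3E,7E,11E,15E,19E)-1-iodo-4,8,12,16,20,24-hexamethylpentacosa-3,7,11,15,19,23-hexaene F9. Lithiation of F9 (t-BuLi), transmetalation with ZnCl2 and Negishi coupling with F7 (Pd(PPh3)4) should give 28 with retention of the E geometry.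

Step 7 (deborylative alkylation). What may go wrong: attack at the tertiary allylic terminus (SN2'), elimination to a diene, or ether formation by tert-butoxide. Fallback: the extra carbon is inserted at boron instead of being attached at carbon. It sets out from bromide 9 and comes back at 10. Borylation of 9 under zerovalent-palladium catalysis (B2pin2, Pd2(dba)3 cat., THF) should give (all-E)-hexaprenyl pinacol boronate F10. Matteson homologation (ICH2Cl, n-BuLi, THF, −78 °C to rt: addition of LiCH2Cl to boron, then 1,2-shift of the allyl group) then gives 10.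

**Further compounds**

F1 | step 11 | 4-methoxy-2,3-dimethylphenol | COc1ccc(O)c(C)c1C
F2 | step 11 | 4-methoxy-2,3-dimethylphenyl acetate | COc1ccc(OC(C)=O)c(C)c1C
F3 | step 11 | 5-bromo-4-methoxy-2,3-dimethylphenyl acetate | COc1c(Br)cc(OC(C)=O)c(C)c1C
F4 | step 11 | 5-[(3R)-3-hydroxy-3,7-dimethyloct-6-en-1-yl]-4-methoxy-2,3-dimethylphenol | COc1c(CC[C@](C)(O)CCC=C(C)C)cc(O)c(C)c1C
F5 | step 17 | (2R)-2-[(3E)-4-methyloct-3-en-7-yn-1-yl]-2,7,8-trimethyl-6-(triisopropylsilyloxy)chroman | C#CCC/C(C)=C/CC[C@]1(C)CCc2cc(O[Si](C(C)C)(C(C)C)C(C)C)c(C)c(C)c2O1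
F6 | step 17 | (2R)-2-[(3E)-4-methylnon-3-en-7-yn-1-yl]-2,7,8-trimethyl-6-(triisopropylsilyloxy)chroman | CC#CCC/C(C)=C/CC[C@]1(C)CCc2cc(O[Si](C(C)C)(C(C)C)C(C)C)c(C)c(C)c2O1
F7 | step 17 | (2R)-2-[(3E,7E)-8-iodo-4-methylnona-3,7-dien-1-yl]-2,7,8-trimethyl-6-(triisopropylsilyloxy)chroman | C/C(I)=C\CC/C(C)=C/CC[C@]1(C)CCc2cc(O[Si](C(C)C)(C(C)C)C(C)C)c(C)c(C)c2O1
F8 | step 17 | (3E,7E,11E,15E,19E)-4,8,12,16,20,24-hexamethylpentacosa-3,7,11,15,19,23-hexaen-1-ol | CC(C)=CCC/C(C)=C/CC/C(C)=C/CC/C(C)=C/CC/C(C)=C/CC/C(C)=C/CCO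
F9 | step 17 | (3E,7E,11E,15E,19E)-1-iodo-4,8,12,16,20,24-hexamethylpentacosa-3,7,11,15,19,23-hexaene | CC(C)=CCC/C(C)=C/CC/C(C)=C/CC/C(C)=C/CC/C(C)=C/CC/C(C)=C/CCI
F10 | step 7 | (all-E)-hexaprenyl pinacol boronate | CC(C)=CCC/C(C)=C/CC/C(C)=C/CC/C(C)=C/CC/C(C)=C/CC/C(C)=C/CB1OC(C)(C)C(C)(C)O1
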